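**Plan**

1. Retrosynthesis: the three C(aryl)–C(β) bonds of the cinnamoyl arms are cut first (threefold Mizoroki–Heck transform), then the three N–C(=O) amide bonds of the tris-acrylamide that remains.
2. Enabling feature: every arm ends in a 4-hydroxyphenyl ring whose ipso carbon is joined by an sp2–sp2 bond to the β-carbon of an α,β-unsaturated amide (Ar–CH=CH–C(=O)N). These three bonds lie at the periphery, remote from N1, N5 and N10 of the polyamine chain.
3. Forward: spermidine (1) is acylated on all three nitrogens with three equivalents of acryloyl chloride (2) to the triacrylamide (3), and 3 is then arylated with three equivalents of 4-iodophenol (4) to give the target (5). The chain stays acyclic; no ring is formed.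
4. Stereochemistry: there is no stereocentre. The three (E) double bonds arise in the Heck step from syn carbopalladation followed by syn β-hydride elimination.
5. No protecting group is used: the phenols stay free and the amide N–H bonds are inert under the coupling conditions.

Key step: step 2

Remark: each step acts on three like sites and consumes three equivalents of its second reactant (1 + 3 × 2 → 3; 3 + 3 × 4 → 5). The first equivalent stands on the Reactants line and the two further ones under the reagents that add atoms. The short-lived mixtures of partly acylated or partly arylated regioisomers are not single compounds and are not counted as separate intermediates.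

**Step 1**
Reactants: 1 spermidine (N-(3-aminopropyl)butane-1,4-diamine; N1 is the NH2 of the propyl end, N5 the central NH, N10 the NH2 of the butyl end); 2 acryloyl chloride (three equivalents are incorporated)
Product: 3 N1,N5,N10-triacryloylspermidine (N-[4-(acryloylamino)butyl]-N-[3-(acryloylamino)propyl]acrylamide)
Conditions: acryloyl chloride (3.6 equiv in total, dropwise), NaOH (2 M aq, 4 equiv), CH2Cl2, BHT (2,6-di-tert-butyl-4-methylphenol, cat.), 0 °C to rt
Reagents that add atoms: acryloyl chloride, the second plus third equivalent of compound 2, C=CC(=O)Cl.C=CC(=O)Cl
Why: Schotten–Baumann N-acylation, in which the acid chloride at 0 °C should acylate the two primary and the one secondary amine far faster than any nitrogen adds in conjugate fashion to an acryloyl group, while aqueous NaOH takes up the three equivalents of HCl so that all three nitrogens stay nucleophilic and BHT suppresses radical polymerisation of the triacrylamide during reaction and concentration.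

**Step 2**
Reactants: 3 N1,N5,N10-triacryloylspermidine; 4 4-iodophenol (three equivalents are incorporated)
Product: 5 N1,N5,N10-tri-(E)-p-coumaroylspermidine (all three alkenes E)
Conditions: 4-iodophenol (4.5 equiv in total), Pd(OAc)2 (5 mol % per alkene), n-Bu4NCl (3 equiv), NaHCO3 (7.5 equiv), BHT (cat.), DMF, 70 °C, under argon
Reagents that add atoms: 4-iodophenol, the second plus third equivalent of compound 4, Oc1ccc(I)cc1.Oc1ccc(I)cc1
Why: Pd(OAc)2 is reduced in the flask to chloride-stabilised zerovalent palladium, which inserts into the C–I bond of 4; the resulting arylpalladium iodide (divalent palladium) coordinates an acrylamide C=C, adds across it in a syn fashion with the aryl group going to the unsubstituted β-carbon, and syn β-hydride elimination releases the cinnamamide while NaHCO3 takes up HI and returns zerovalent palladium to the cycle, which turns over three times per molecule of 3. The closest known reaction type is the ligand-free, phase-transfer Mizoroki–Heck arylation of secondary and N,N-dialkyl acrylamides with aryl iodides, unprotected iodophenols included; here the same event is run at three electronically alike, mutually remote acrylamide termini of one molecule. No ring closes and no stereocentre is created; the only stereochemical element is the geometry of the three new 1,2-disubstituted alkenes, which should be (E) because the σ-alkylpalladium species eliminates from the rotamer that keeps aryl and carboxamide apart. The step needs β-regioselectivity, secured by the polarised, monosubstituted, electron-poor alkene; C-arylation rather than O- or N-arylation, secured by the mild bicarbonate base and by the absence of ligands that promote C–O or C–N coupling; and full threefold conversion without a second arylation of any arm, secured by the excess of 4 and by the much slower insertion of the disubstituted product alkene. The moderate temperature and BHT should keep the polyacrylamide from cross-linking before it is consumed.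

**Compound list**

1 | spermidine, N-(3-aminopropyl)butane-1,4-diamine | NCCCCNCCCN | starting material
2 | acryloyl chloride, prop-2-enoyl chloride | C=CC(=O)Cl | starting material
3 | N1,N5,N10-triacryloylspermidine | C=CC(=O)NCCCCN(CCCNC(=O)C=C)C(=O)C=C | intermediate
4 | 4-iodophenol | Oc1ccc(I)cc1 | starting material
5 | N1,N5,N10-tri-(E)-p-coumaroylspermidine | O=C(/C=C/c1ccc(O)cc1)NCCCCN(CCCNC(=O)/C=C/c1ccc(O)cc1)C(=O)/C=C/c1ccc(O)cc1 | target

**Step count and risks**

Total step count: 2
Longest linear sequence: 2 steps (1 → 3 → 5)

Steps most likely to fail (the route has only two steps, so both are ranked, the riskier first):

1. Step 2. The catalyst may aggregate to inactive palladium black before the third arylation of a molecule is complete, and the acrylamide groups of the substrate may cross-link by radical polymerisation at the reaction temperature. Either process would stop conversion at partial arylation or lose material to an insoluble network. The fallback sets out from 1 and comes back to the route at 5. It gives up the late aryl–vinyl bond formation and brings the cinnamoyl arms in preformed, so that neither a polymerisable substrate nor a palladium cycle is involved. Commercial (E)-4-acetoxycinnamic acid (CC(=O)Oc1ccc(/C=C/C(=O)O)cc1) would be converted with oxalyl chloride and catalytic DMF in CH2Cl2 into (E)-4-acetoxycinnamoyl chloride F1. Compound 1 would then be acylated at all three nitrogens with three equivalents of F1 (NaHCO3 (aq)/CH2Cl2, 0 °C) to give N1,N5,N10-tris[(E)-4-acetoxycinnamoyl]spermidine F2. Methanolysis of the three aryl acetates (K2CO3 cat., MeOH, rt), which should leave the amides and the (E) alkenes untouched, would deliver 5.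

2. Step 1. Conjugate addition of not yet acylated amine nitrogens to acryloyl groups may compete with N-acylation, the product may polymerise on concentration, and the polar triamide may partition into the aqueous phase. The fallback sets out from 1 and comes back to the route at 3. It masks the acrylamide as a saturated β-chloro amide until all nitrogens are acylated. Compound 1 would be acylated with three equivalents of commercial 3-chloropropanoyl chloride (ClCCC(=O)Cl; NaHCO3 (aq)/CH2Cl2, 0 °C) to N1,N5,N10-tris(3-chloropropanoyl)spermidine F3, a storable triamide that carries no Michael acceptor while free amine is present. Threefold dehydrochlorination (NaOH, THF/water, 60 °C, BHT) would then unveil the three acrylamides of 3 shortly before the coupling.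

**Further compounds**

F1 | step 2 | (E)-4-acetoxycinnamoyl chloride | CC(=O)Oc1ccc(/C=C/C(=O)Cl)cc1
F2 | step 2 | N1,N5,N10-tris[(E)-4-acetoxycinnamoyl]spermidine | CC(=O)Oc1ccc(/C=C/C(=O)NCCCCN(CCCNC(=O)/C=C/c2ccc(OC(C)=O)cc2)C(=O)/C=C/c2ccc(OC(C)=O)cc2)cc1
F3 | step 1 | N1,N5,N10-tris(3-chloropropanoyl)spermidine | ClCCC(=O)NCCCCN(CCCNC(=O)CCCl)C(=O)CCCl
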